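**Retrosynthetic overview**
1. Target ⇐ its bis(isopropyl ether) (BCl3). The biaryl axis is made racemic and resolved on a chiral phase just before this last step.
2. Pyridine ring (formed last): 1-methyl from a 1-chloroisoquinoline ⇐ isoquinolin-1(2H)-one ⇐ o-toluate + N-methoxy-N-methylacetamide (lateral lithiation), then NH4OAc.
3. Isoquinoline carbocycle (formed second), key C–C bond: 3-naphthyl-6-methylsalicylate ⇐ (DDQ) cyclohexenone ⇐ intermolecular Michael addition of a γ-naphthyl acetoacetate to crotonaldehyde, then ring-closing aldol condensation. The aryl–aryl bond of the target is the naphthyl–CH2 bond of the keto ester, so no biaryl coupling is needed.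
4. γ-Naphthyl acetoacetate ⇐ naphthylacetic acid + Meldrum's acid ⇐ 1-bromonaphthalene + oxirane.
5. Naphthalene (its second ring is formed first): 8-isopropoxy-3-methyl-1-naphthol ⇐ anionic annulation of an o-methallyl benzamide ⇐ N,N-diethylsalicylamide (directed ortho metalation).

Assumption: the SMILES has no stereodescriptor; the only stereo element is the C7–C1' axis, taken here as M for the ent series (if P is meant, the other fraction of step 16 is carried on), and the axis descriptor is given in the names because SMILES cannot show it.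

Abbreviation used in names: Ar = 4-methoxy-2-methyl-5-(propan-2-yloxy)naphthalen-1-yl.

**Route**

Step 1
Reactants: 1 N,N-diethyl-2-hydroxybenzamide
Product: 2 N,N-diethyl-2-(propan-2-yloxy)benzamide
Conditions: 2-bromopropane, K2CO3, DMF, 70 °C
Reagents that add atoms: 2-bromopropane, CC(C)Br
Why: Williamson ether synthesis on the phenoxide; the tertiary amide is inert and the isopropyl ether later survives organolithium reagents.

Step 2
Reactants: 2 N,N-diethyl-2-(propan-2-yloxy)benzamide; 3 3-bromo-2-methylprop-1-ene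
Product: 6 N,N-diethyl-2-(2-methylprop-2-en-1-yl)-6-(propan-2-yloxy)benzamide, via ortho-lithiated amide 4 (not isolated), via arylmagnesium bromide 5 (not isolated)
Conditions: s-BuLi, TMEDA, THF, –78 °C; MgBr2·OEt2, –78 → 0 °C; 3, –78 °C → rt
Reagents that add atoms: none
Why: Directed ortho metalation, in which the tertiary amide outranks the ether so lithiation goes to C6, and transmetalation to magnesium gives clean allylation instead of proton transfer.

Step 3
Reactants: 6 N,N-diethyl-2-(2-methylprop-2-en-1-yl)-6-(propan-2-yloxy)benzamide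
Product: 8 3-methyl-8-(propan-2-yloxy)naphthalen-1-ol, via keto tautomer 7 (not isolated)
Conditions: MeLi (2.2 equiv), THF, –78 °C → rt; aq NH4Cl
Reagents that add atoms: none
Why: Anionic ring annulation of an o-allylbenzamide (Sibi–Snieckus naphthol synthesis): the benzylic-allylic CH2 is deprotonated, the allyl terminus attacks the hindered amide in a six-ring closure, diethylamide leaves and 7 enolises to the naphthol.

Step 4
Reactants: 8 3-methyl-8-(propan-2-yloxy)naphthalen-1-ol
Product: 9 1-methoxy-3-methyl-8-(propan-2-yloxy)naphthalene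
Conditions: MeI, K2CO3, acetone, reflux
Reagents that add atoms: iodomethane, CI
Why: Williamson methylation of the naphthol fixes the methyl ether on the oxygen that must stay methylated in the target.

Step 5
Reactants: 9 1-methoxy-3-methyl-8-(propan-2-yloxy)naphthalene
Product: 10 1-bromo-4-methoxy-2-methyl-5-(propan-2-yloxy)naphthalene
Conditions: NBS (1.05 equiv), MeCN, 0 °C → rt
Reagents that add atoms: N-bromosuccinimide, O=C1CCC(=O)N1Br
Why: Electrophilic aromatic bromination at the position para to the methoxy group and ortho to the methyl group, which is activated by both and so is favoured over the position para to the isopropoxy group.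

Step 6
Reactants: 10 1-bromo-4-methoxy-2-methyl-5-(propan-2-yloxy)naphthalene; 11 oxirane
Product: 13 2-[4-methoxy-2-methyl-5-(propan-2-yloxy)naphthalen-1-yl]ethan-1-ol, via naphthyllithium 12 (not isolated)
Conditions: n-BuLi, THF, –78 °C; 11 (3 equiv), –78 °C → rt; aq NH4Cl
Reagents that add atoms: none
Why: Bromine–lithium exchange followed by epoxide ring opening puts the two-carbon chain exactly on the brominated carbon.

Step 7
Reactants: 13 2-[4-methoxy-2-methyl-5-(propan-2-yloxy)naphthalen-1-yl]ethan-1-ol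
Product: 15 [4-methoxy-2-methyl-5-(propan-2-yloxy)naphthalen-1-yl]acetic acid, via arylacetaldehyde 14 (not isolated)
Conditions: TEMPO (0.2 equiv), PhI(OAc)2 (2.2 equiv), MeCN/H2O 1:1, rt
Reagents that add atoms: water, O
Why: Oxoammonium (TEMPO) oxidation of the primary alcohol through the aldehyde hydrate to the acid, mild enough for the electron-rich naphthalene.

Step 8
Reactants: 15 [4-methoxy-2-methyl-5-(propan-2-yloxy)naphthalen-1-yl]acetic acid; 16 2,2-dimethyl-1,3-dioxane-4,6-dione (Meldrum's acid)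
Product: 18 ethyl 4-Ar-3-oxobutanoate, via acyl Meldrum's acid 17 (not isolated)
Conditions: DCC, DMAP, CH2Cl2, 0 °C → rt; filter; EtOH, reflux
Reagents that add atoms: ethanol, CCO
Why: Claisen-type C-acylation of Meldrum's acid followed by ethanolysis with loss of acetone and CO2 (Oikawa–Yonemitsu β-keto ester synthesis).

Step 9
Reactants: 18 ethyl 4-Ar-3-oxobutanoate; 19 (E)-but-2-enal
Product: 22 ethyl 6-methyl-3-Ar-2-oxocyclohex-3-ene-1-carboxylate (racemic diastereomer mixture), via Michael adduct 20 (not isolated), via aldol 21 (not isolated)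
Conditions: NaOEt (0.1 equiv), EtOH, 0 °C, slow addition of 19, → rt; then HCl (g), EtOH, 0 °C → rt
Reagents that add atoms: none
Why: Intermolecular Michael addition of the doubly activated carbon of the β-keto ester to the enal, then intramolecular aldol condensation of the benzylic γ-CH2 onto the aldehyde (Hauser-type Robinson annulation); the sp3 centres formed are uncontrolled and are erased in step 10.

Step 10
Reactants: 22 ethyl 6-methyl-3-Ar-2-oxocyclohex-3-ene-1-carboxylate
Product: 23 ethyl 2-hydroxy-6-methyl-3-Ar-benzoate (racemic at the axis)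
Conditions: DDQ (1.2 equiv), 1,4-dioxane, 80 °C
Reagents that add atoms: none
Why: Quinone dehydrogenation of the enolised β-keto ester is driven by aromatisation to the salicylate, and the biaryl axis appears here as a racemate.

Step 11
Reactants: 23 ethyl 2-hydroxy-6-methyl-3-Ar-benzoate
Product: 24 ethyl 6-methyl-3-Ar-2-(propan-2-yloxy)benzoate
Conditions: 2-iodopropane (3 equiv), Cs2CO3, DMF, 60 °C
Reagents that add atoms: 2-iodopropane, CC(C)I
Why: Williamson ether synthesis on the caesium phenoxide masks the acidic phenol before lateral lithiation and shields the ester from nucleophiles.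

Step 12
Reactants: 24 ethyl 6-methyl-3-Ar-2-(propan-2-yloxy)benzoate; 25 N-methoxy-N-methylacetamide
Product: 27 ethyl 6-(2-oxopropyl)-3-Ar-2-(propan-2-yloxy)benzoate, via benzylic lithium compound 26 (not isolated)
Conditions: LiN(i-Pr)2 (1.2 equiv), THF, –78 °C; 25, –78 → –20 °C; aq NH4Cl
Reagents that add atoms: none
Why: Lateral lithiation of the o-toluate (the methyl ortho to the ester is the only activated benzylic site) and acylation with a Weinreb amide, which stops cleanly at the ketone.

Step 13
Reactants: 27 ethyl 6-(2-oxopropyl)-3-Ar-2-(propan-2-yloxy)benzoate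
Product: 29 3-methyl-7-Ar-8-(propan-2-yloxy)isoquinolin-1(2H)-one, via enamine 28 (not isolated)
Conditions: NH4OAc (10 equiv), AcOH, 100 °C
Reagents that add atoms: ammonium acetate, CC(=O)[O-].[NH4+]
Why: Condensation of ammonia with the ketone and intramolecular aminolysis of the neighbouring ester (lactamisation) gives the aromatic isoquinolinone.

Step 14
Reactants: 29 3-methyl-7-Ar-8-(propan-2-yloxy)isoquinolin-1(2H)-one
Product: 30 1-chloro-3-methyl-7-Ar-8-(propan-2-yloxy)isoquinoline
Conditions: POCl3, 90 °C; ice, aq NaHCO3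
Reagents that add atoms: phosphoryl chloride, O=P(Cl)(Cl)Cl
Why: Deoxychlorination of the lactam through its O-phosphorylated imidate; aryl isopropyl and methyl ethers tolerate POCl3.

Step 15
Reactants: 30 1-chloro-3-methyl-7-Ar-8-(propan-2-yloxy)isoquinoline
Product: 31 racemic 1,3-dimethyl-7-Ar-8-(propan-2-yloxy)isoquinoline
Conditions: trimethylboroxine, PdCl2(dppf) (5 mol %), K2CO3, 1,4-dioxane/H2O, 100 °C
Reagents that add atoms: trimethylboroxine, CB1OB(C)OB(C)O1
Why: Suzuki–Miyaura methylation, in which the C–Cl bond next to the ring nitrogen adds readily to zerovalent palladium.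

Step 16
Reactants: 31 racemic 1,3-dimethyl-7-Ar-8-(propan-2-yloxy)isoquinoline
Product: 32 (M)-1,3-dimethyl-7-Ar-8-(propan-2-yloxy)isoquinoline
Conditions: preparative HPLC, cellulose tris(3,5-dimethylphenylcarbamate) on silica, n-hexane/i-PrOH/Et2NH, 20 °C; M fraction identified by ECD
Reagents that add atoms: none
Why: Resolution of atropisomers: the axis carries an alkoxy group, a methyl group and the peri-fused ring as ortho substituents and is configurationally stable at room temperature, so the enantiomers separate on the chiral phase and this step sets the only stereo element (all heated steps lie before it).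

Step 17
Reactants: 32 (M)-1,3-dimethyl-7-Ar-8-(propan-2-yloxy)isoquinoline
Product: 33 (M)-7-(5-hydroxy-4-methoxy-2-methylnaphthalen-1-yl)-1,3-dimethylisoquinolin-8-ol (ent-dioncophylleine A as given)
Conditions: BCl3 (6 equiv), CH2Cl2, –78 → 0 °C; MeOH, then aq NaHCO3
Reagents that add atoms: none
Why: Lewis-acid ether cleavage: BCl3 ionises the two secondary isopropyl ethers far faster than the methyl ether, and the low temperature leaves the axis (same M descriptor, priorities unchanged) untouched.

**Compound list**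
1 | N,N-diethyl-2-hydroxybenzamide | CCN(CC)C(=O)c1ccccc1O | starting material
2 | N,N-diethyl-2-(propan-2-yloxy)benzamide | CCN(CC)C(=O)c1ccccc1OC(C)C | intermediate
3 | 3-bromo-2-methylprop-1-ene | CC(=C)CBr | starting material
4 | N,N-diethyl-2-lithio-6-(propan-2-yloxy)benzamide | [Li]c1cccc(OC(C)C)c1C(=O)N(CC)CC | intermediate
5 | [2-(diethylcarbamoyl)-3-(propan-2-yloxy)phenyl]magnesium bromide | Br[Mg]c1cccc(OC(C)C)c1C(=O)N(CC)CC | intermediate
6 | N,N-diethyl-2-(2-methylprop-2-en-1-yl)-6-(propan-2-yloxy)benzamide | CCN(CC)C(=O)c1c(CC(C)=C)cccc1OC(C)C | intermediate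
7 | 3-methyl-8-(propan-2-yloxy)naphthalen-1(4H)-one | CC1=CC(=O)c2c(OC(C)C)cccc2C1 | intermediate
8 | 3-methyl-8-(propan-2-yloxy)naphthalen-1-ol | Cc1cc(O)c2c(OC(C)C)cccc2c1 | intermediate
9 | 1-methoxy-3-methyl-8-(propan-2-yloxy)naphthalene | COc1cc(C)cc2cccc(OC(C)C)c12 | intermediate
10 | 1-bromo-4-methoxy-2-methyl-5-(propan-2-yloxy)naphthalene | COc1cc(C)c(Br)c2cccc(OC(C)C)c12 | intermediate
11 | oxirane | C1CO1 | starting material
12 | [4-methoxy-2-methyl-5-(propan-2-yloxy)naphthalen-1-yl]lithium | COc1cc(C)c([Li])c2cccc(OC(C)C)c12 | intermediate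
13 | 2-[4-methoxy-2-methyl-5-(propan-2-yloxy)naphthalen-1-yl]ethan-1-ol | COc1cc(C)c(CCO)c2cccc(OC(C)C)c12 | intermediate
14 | [4-methoxy-2-methyl-5-(propan-2-yloxy)naphthalen-1-yl]acetaldehyde | COc1cc(C)c(CC=O)c2cccc(OC(C)C)c12 | intermediate
15 | [4-methoxy-2-methyl-5-(propan-2-yloxy)naphthalen-1-yl]acetic acid | COc1cc(C)c(CC(=O)O)c2cccc(OC(C)C)c12 | intermediate
16 | 2,2-dimethyl-1,3-dioxane-4,6-dione | CC1(C)OC(=O)CC(=O)O1 | starting material
17 | 5-(Ar-acetyl)-2,2-dimethyl-1,3-dioxane-4,6-dione | COc1cc(C)c(CC(=O)C2C(=O)OC(C)(C)OC2=O)c2cccc(OC(C)C)c12 | intermediate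
18 | ethyl 4-Ar-3-oxobutanoate | CCOC(=O)CC(=O)Cc1c(C)cc(OC)c2c(OC(C)C)cccc12 | intermediate
19 | (E)-but-2-enal | C/C=C/C=O | starting material
20 | ethyl 2-(Ar-acetyl)-3-methyl-5-oxopentanoate (diastereomer mixture) | CCOC(=O)C(C(C)CC=O)C(=O)Cc1c(C)cc(OC)c2c(OC(C)C)cccc12 | intermediate
21 | ethyl 4-hydroxy-6-methyl-3-Ar-2-oxocyclohexane-1-carboxylate (diastereomer mixture) | CCOC(=O)C1C(C)CC(O)C(c2c(C)cc(OC)c3c(OC(C)C)cccc23)C1=O | intermediate
22 | ethyl 6-methyl-3-Ar-2-oxocyclohex-3-ene-1-carboxylate (racemic diastereomer mixture) | CCOC(=O)C1C(C)CC=C(c2c(C)cc(OC)c3c(OC(C)C)cccc23)C1=O | intermediate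
23 | ethyl 2-hydroxy-6-methyl-3-Ar-benzoate (racemic axis) | CCOC(=O)c1c(C)ccc(-c2c(C)cc(OC)c3c(OC(C)C)cccc23)c1O | intermediate
24 | ethyl 6-methyl-3-Ar-2-(propan-2-yloxy)benzoate (racemic axis) | CCOC(=O)c1c(C)ccc(-c2c(C)cc(OC)c3c(OC(C)C)cccc23)c1OC(C)C | intermediate
25 | N-methoxy-N-methylacetamide | CC(=O)N(C)OC | starting material
26 | ethyl 6-(lithiomethyl)-3-Ar-2-(propan-2-yloxy)benzoate | CCOC(=O)c1c(C[Li])ccc(-c2c(C)cc(OC)c3c(OC(C)C)cccc23)c1OC(C)C | intermediate
27 | ethyl 6-(2-oxopropyl)-3-Ar-2-(propan-2-yloxy)benzoate (racemic axis) | CCOC(=O)c1c(CC(C)=O)ccc(-c2c(C)cc(OC)c3c(OC(C)C)cccc23)c1OC(C)C | intermediate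
28 | ethyl 6-(2-aminoprop-1-en-1-yl)-3-Ar-2-(propan-2-yloxy)benzoate | CCOC(=O)c1c(C=C(C)N)ccc(-c2c(C)cc(OC)c3c(OC(C)C)cccc23)c1OC(C)C | intermediate
29 | 3-methyl-7-Ar-8-(propan-2-yloxy)isoquinolin-1(2H)-one (racemic axis) | Cc1cc2ccc(-c3c(C)cc(OC)c4c(OC(C)C)cccc34)c(OC(C)C)c2c(=O)[nH]1 | intermediate
30 | 1-chloro-3-methyl-7-Ar-8-(propan-2-yloxy)isoquinoline (racemic axis) | Cc1cc2ccc(-c3c(C)cc(OC)c4c(OC(C)C)cccc34)c(OC(C)C)c2c(Cl)n1 | intermediate
31 | racemic 1,3-dimethyl-7-Ar-8-(propan-2-yloxy)isoquinoline | Cc1cc2ccc(-c3c(C)cc(OC)c4c(OC(C)C)cccc34)c(OC(C)C)c2c(C)n1 | intermediate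
32 | (M)-1,3-dimethyl-7-Ar-8-(propan-2-yloxy)isoquinoline | Cc1cc2ccc(-c3c(C)cc(OC)c4c(OC(C)C)cccc34)c(OC(C)C)c2c(C)n1 | intermediate
33 | (M)-7-(5-hydroxy-4-methoxy-2-methylnaphthalen-1-yl)-1,3-dimethylisoquinolin-8-ol | COc1cc(C)c(-c2ccc3cc(C)nc(C)c3c2O)c2cccc(O)c12 | target

**Step count and risks**
Total: 17 steps. Longest linear sequence: 17 steps (1 → 33); all other building blocks are purchased.

Step 9 is the most exposed step: the ring-closing aldol condensation must occur at a benzylic carbon that carries a 2-methyl-1-naphthyl group, and crotonaldehyde can oligomerise under base. The fallback sets out from 18 and uses a Lewis-acid [3+3] aldol sequence instead. Me3SiCl/Et3N gives ethyl 4-Ar-3-[(trimethylsilyl)oxy]but-2-enoate F2. LiN(i-Pr)2 then Me3SiCl gives the bis-silyl dienol ether 1-ethoxy-4-Ar-1,3-bis[(trimethylsilyl)oxy]buta-1,3-diene F3. With TiCl4 in CH2Cl2 (–78 °C → rt), the terminal diene carbon adds to the acetal of 4,4-dimethoxybutan-2-one (CC(=O)CC(OC)OC) in a Mukaiyama aldol reaction; the inner carbon then closes onto the ketone, and loss of methanol and water gives the aromatic salicylate directly. The fallback comes back to the route at 23, bypassing 22 and the DDQ step.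

Step 5 may give some of the regioisomer brominated para to the isopropoxy group. The fallback sets out from 8 and uses the free hydroxyl, the strongest director in the molecule, to fix the site: NBS (1.0 equiv), CH2Cl2, –40 °C gives 4-bromo-3-methyl-8-(propan-2-yloxy)naphthalen-1-ol F1. MeI/K2CO3 in acetone then methylates it, and the route is rejoined at 10.

Step 16 fails if the enantiomers of 31 do not separate on a preparative scale. The fallback sets out from 31 and replaces chromatography on a chiral phase by covalent diastereomers. BCl3 (as in step 17) gives racemic 7-(5-hydroxy-4-methoxy-2-methylnaphthalen-1-yl)-1,3-dimethylisoquinolin-8-ol F4. Esterification of both phenols with (S)-naproxen (DCC, DMAP, CH2Cl2, 0 °C) gives two diastereomeric diesters, separated on silica or by crystallisation into the M-configured bis[(S)-2-(6-methoxynaphthalen-2-yl)propanoate] F5 and its P-configured diastereomer F6. LiOH in THF/H2O at 0 °C cleaves F5 (axis assigned by ECD on the cleaved material), and the fallback comes back to the route at 33.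

Further compounds
F1 | step 5 | 4-bromo-3-methyl-8-(propan-2-yloxy)naphthalen-1-ol | Cc1cc(O)c2c(OC(C)C)cccc2c1Br
F2 | step 9 | ethyl 4-Ar-3-[(trimethylsilyl)oxy]but-2-enoate (E/Z mixture) | CCOC(=O)C=C(Cc1c(C)cc(OC)c2c(OC(C)C)cccc12)O[Si](C)(C)C
F3 | step 9 | 1-ethoxy-4-Ar-1,3-bis[(trimethylsilyl)oxy]buta-1,3-diene (isomer mixture) | CCOC(O[Si](C)(C)C)=CC(=Cc1c(C)cc(OC)c2c(OC(C)C)cccc12)O[Si](C)(C)C
F4 | step 16 | racemic 7-(5-hydroxy-4-methoxy-2-methylnaphthalen-1-yl)-1,3-dimethylisoquinolin-8-ol | COc1cc(C)c(-c2ccc3cc(C)nc(C)c3c2O)c2cccc(O)c12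
F5 | step 16 | (M)-axis bis[(S)-2-(6-methoxynaphthalen-2-yl)propanoate] of 33 | COc1cc(C)c(-c2ccc3cc(C)nc(C)c3c2OC(=O)[C@@H](C)c2ccc3cc(OC)ccc3c2)c2cccc(OC(=O)[C@@H](C)c3ccc4cc(OC)ccc4c3)c12
F6 | step 16 | (P)-axis diastereomer of F5 | COc1cc(C)c(-c2ccc3cc(C)nc(C)c3c2OC(=O)[C@@H](C)c2ccc3cc(OC)ccc3c2)c2cccc(OC(=O)[C@@H](C)c3ccc4cc(OC)ccc4c3)c12
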